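A pitfall: an excess read late in a short run looks like a property of the recipe, but here it moves with the clock. The free catalyst takes left-handed substrate and reagent to left-handed product, and the racemization catalyst turns each substrate into the other.

the same everywhere: left-handed substrate 20 mM; right-handed substrate 20 mM; free catalyst 0.24 mM; added ligand 0.77 mM

| run | reagent | racemization catalyst | remark | time |
|---|---|---|---|---|
| ash | 80 mM | 0.069 mM | run made earlier |  |
| Monday's | 80.0 mM | 0.13 mM |  | 1.0 h |
| Thursday's | 80.0 mM | 0.040 mM |  | 1.0 h |

ash run (percent of the left-handed substrate and right-handed substrate together charged)

| time / min | right-handed substrate / % | left-handed substrate / % | left-handed product / % |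
|---|---|---|---|
| 6.00 | 46.7 | 8.3 | 44.2 |
| 12.0 | 43.8 | 3.3 | 51.9 |
| 20.0 | 39.9 | 2.2 | 56.7 |
| 25.0 | 37.1 | 3.0 | 58.0 |
| 30.0 | 35.4 | 1.9 | 60.5 |

(scatter of a reading: 0.3 percentage points)

- free catalyst is single-handed; left-handed substrate and right-handed substrate are mirror images of each other, charged as a racemate, each of them at the stated concentration
- an excess is the difference of the two amounts in percent of their sum
- an excess is below zero if the other one leads
- no earlier run changes the charge of racemization catalyst; that part of a forecast is a guess

- the flask that ends with the higher excess of right-handed substrate over left-handed substrate among what is left of the two, or "neither" when 2 percentage points or less lies between them (Monday's / Thursday's / neither)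
- excess of right-handed substrate over left-handed substrate among what is left of the two at the end, Monday's
- excess of right-handed substrate over left-handed substrate among what is left of the two at the end, Thursday's

We read the ash run as a ladder. On the first rung, c(left-handed substrate) falls at 0.299 min⁻¹, a life of 2.32 min. On the last rung, c(right-handed substrate) drains at 0.0115 min⁻¹, a life of 60.0 min. Because the first life is far shorter than the last, we take the left-handed substrate as consumed as fast as it is fed, so kL·c(left-handed substrate) equals kr·(c(right-handed substrate) − c(left-handed substrate)). Here kL is its pseudo-first-order consumption frequency and kr the racemization frequency. The excess is then kL/(kL + 2kr).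

We take the drain as kr. Dividing by the ash charge gives 2.79 L mol⁻¹ s⁻¹, the racemization frequency per unit concentration of racemization catalyst charged. Using it at other charges is a guess.

The late ash excess, 88.1%, makes kL 0.171 min⁻¹. That is 57.2% of its early value. One reagent per product would leave 69.8% of the reagent at the last ash reading, which is more than that share. So if kL follows reagent, reagent also goes elsewhere. Continuing that fall and taking it alike in both flasks, our own reckoning puts kL at 0.0704 min⁻¹ at the end, giving 61.8% for Monday's and 84.0% for Thursday's.

The forecast, “My guess is that kr scales linearly with racemization catalyst”, names Thursday's, with 75% for Monday's and 92% for Thursday's. We part on kL at the hour: the forecast takes 0.13 to 0.155 per minute.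

    racemization catalyst + added ligand ⇌ idle complex (K = 3500 L mol⁻¹, k = 15.0 L mol⁻¹ s⁻¹)
    left-handed substrate + racemization catalyst ⇌ right-handed substrate + racemization catalyst, rate k2*[racemization catalyst]*[left-handed substrate] forward; the back reaction follows from the equilibrium constant (k = 10.0 L mol⁻¹ s⁻¹)
    reagent + free catalyst + left-handed substrate → free catalyst + left-handed product (k = 370 L² mol⁻² s⁻¹)
    reagent + free catalyst + right-handed substrate → free catalyst + right-handed product (k = 2.80 L² mol⁻² s⁻¹)
    2 reagent → homo dimer (k = 0.00400 L mol⁻¹ s⁻¹)

Thursday's ends higher, 88.5% against 62.3% for Monday's. Through the hour, consumption of left-handed substrate and racemization ran together while reagent fell to 19% of its charge in Monday's flask and 23% in Thursday's. With 2.79 L mol⁻¹ s⁻¹, those excesses mean a kL of 0.0718 min⁻¹ for Monday's and 0.103 min⁻¹ for Thursday's. A neighbour of Thursday's flask holds 0.14 mM of free catalyst, and reagent ends there at 23% too. Scaling Thursday's kL with free catalyst, we reckon 81.8%; that neighbour gives 82.0%.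

(The numbers in the tables were computed for substances that don't exist, and the scatter is random.)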